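(All runs are calculated for substances that don't exist; the scatter is artificial.)

- elm: substrate 0.050 M; run made earlier
- flask: substrate 0.10 M; time 1.5 h

- elm (time / min: target / %, substrate / %): 0.500: 6.0, 79.3; 1.33: 11.4, 57.5; 2.50: 13.3, 40.6; 4.00: 14.4, 30.9; 5.00: 14.8, 26.0; 8.00: 12.5, 21.6; 10.0: 10.8, 18.9

(scatter of a reading: 0.5 percentage points)

- time, not beyond 1.5 h, at which the flask holds most target
- the amount of target, in percent of the substrate charged, at that time



At early times the elm run holds target at 0.0757 of its substrate, after 0.500 min. How does that ratio drift? It climbs to 0.328 at 2.50 min and 0.466 at 4.00 min, and it levels off from 5.00 min on, reading 0.569, 0.579 and 0.571 at the last three times. I call the value where it stands the tail ratio: target over substrate, both as fractions of the charge, over the last three readings of the elm run, read as 0.573, a quasi-steady state.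

So when does target peak? Once the ratio stands still, target follows substrate down. In the elm run the ratio is 0.569 at 5.00 min, and the readings at 4.00 min and 5.00 min differ by 0.4 percentage points with a scatter of 0.5 points, so I place the peak between those two times, at about 14.8% of the charge.

Does the flask, charged at 0.10 M instead of 0.050 M, move it? One run cannot prove otherwise, but the elm ratio holds while substrate falls from 26.0% to 18.9%. I therefore take the curve to repeat in fractions of the charge, with the peak between 0.067 h and 0.083 h.

The forecast gives 15.5% at 0.07 h, expecting “certainly not a late maximum”.

The flask gives 14.8% at 0.0671 h.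

    substrate ⇌ dormant form (K = 0.810, k = 0.00390 s⁻¹)
    substrate ⇌ target (K = 0.930, k = 0.00210 s⁻¹)
    substrate ⇌ isomer of the product (K = 2.60, k = 0.00130 s⁻¹)
    substrate ⇌ third isomer (K = 1.50, k = 7.60 × 10⁻⁴ s⁻¹)
    target → over-reaction product (k = 0.00200 s⁻¹)

The relaxation half-life of substrate and target by that step alone, 2.65 min, is short against the 1.5 h allowed and shorter than the 0.152 h of substrate and third isomer, and in the flask target keeps pace with substrate: the tail ratio times the 5.20% of substrate at 1.50 h gives 2.98%, against 2.65% of target found. In the neighbour flask read at 25 min, the tail ratio times its 11% of substrate gives 6.22%, and 6.12% of target stands there.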